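All constants were chosen freely; what happens was integrated by code.

Follow the catalyst.

    starting material + partner → uncatalysed product (k1 = 2.1 /M/min)
    partner + catalyst intermediate A → free catalyst + target (k2 = 2200 /M/min)
    partner + catalyst intermediate B → free catalyst + second product (k3 = 200 /M/min)
    second substrate + free catalyst ⇌ catalyst intermediate B (K4 = 15 /M, k4 = 600 /M/min)
    starting material + free catalyst ⇌ catalyst intermediate A (K5 = 13 /M, k5 = 24000 /M/min)

in all of them: second substrate 0.0250 M; partner 0.0600 M; free catalyst 0.25 mM; time 1.5 h

| charge | starting material |
|---|---|
| larch | 0.012 M |
| maple | 0.025 M |
| oak | 0.050 M |
| birch | 0.10 M |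
| ash | 0.20 M |

- "hardly changes" means that all values lie within two and a half points (for a concentration: within two and a half percent of the largest)
- run time (larch): 1.5 h

* [target] at the end for larch, maple, oak, birch, ash, in this order
* the shape of the row from first to last (falls all the way / falls, then rises / rises, then falls / hardly changes / rises all the way)

Starting material leaves through two doors: straight to uncatalysed product with partner, or through catalyst intermediate A to target. Catalyst intermediate A falls back at 1850 /min and moves on at 132 /min at full partner; it falls back faster than it moves on, so I treat its formation as an equilibrium. Both doors then carry the product c(starting material)·c(partner), which cancels from their ratio. What remains is 2200 /M/min × 13 /M × c(free catalyst) / 2.1 /M/min. Call it the door ratio: with the catalyst wholly free, rate to target over rate to uncatalysed product is 3.40.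

But the catalyst is shared. Its free part is one over D, where D = 1 + 15 /M·c(second substrate) + 13 /M·c(starting material). The target share, the selectivity, is then the door ratio over the door ratio plus D.

Now replace the curve by its mean. I hold second substrate at its charge and take c(starting material) halfway through the span it crosses. Each passage costs one partner, so the amount used is the smaller of the two charges. I give partner wholly to starting material and assume the time suffices; for larch the half-life by the uncatalysed step alone, with the other concentrations as charged, is 0.092 h, much shorter than the run of 1.5 h.

| flask | mean c(starting material) | D | target share | c(target) |
|---|---|---|---|---|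
| larch | 0.00600 M | 1.45 | 70.1 % | 0.00841 M |
| maple | 0.0125 M | 1.54 | 68.9 % | 0.0172 M |
| oak | 0.0250 M | 1.70 | 66.7 % | 0.0333 M |
| birch | 0.0700 M | 2.29 | 59.8 % | 0.0359 M |
| ash | 0.170 M | 3.58 | 48.7 % | 0.0292 M |

Read down the share column: it sinks slowly from larch to oak, and c(target) still climbs with the charge. Oak is charged with less starting material than partner. Birch is charged with more, so partner, at 0.0600 M in every flask, becomes the limiting reagent there. In my reckoning the amount used therefore rises from 0.050 M in oak to 0.0600 M in birch while the share falls from 66.7 % to 59.8 %, and birch ends higher than oak. From birch to ash the amount used stays at 0.0600 M while the share falls, so my row rises, then falls.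

The mean costs little. Across its span, ash runs from 46.1 % at the start to 51.6 % at the end, on either side of 48.7 %.

The forecast, reckoning the “share going to target” its own way, gives 0.0085 M, 0.0175 M, 0.033 M, 0.035 M and 0.029 M, and the shape rises, then falls. For larch its number is 0.0085 M and mine is 0.00841 M.

The simulation gives 0.00844 M, 0.0173 M, 0.0334 M, 0.0352 M and 0.0291 M: the row rises, then falls, turning at a reading of 0.066 M. In ash after 1.50 h, partner stands at 0 % with 70.1 % of the starting material left. Free catalyst in ash is then 31.3 % of its charge, so the door ratio 3.40 shrinks to 1.07, a target share of 51.7 % at that moment. The ash flask holds 14.5 % of its charged starting material as target and 15.3 % as uncatalysed product.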